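A direct plan would condense the acetophenone A1, which carries a 1,1-dimethylallyl ether, with the ortho-geranyl benzaldehyde A2 to the 2′-hydroxychalcone A3. It would then close ring C by an enantioselective oxa-Michael addition to the flavanone ether A4 and move the allyl group to C6 by a Claisen rearrangement. Its weakest steps would be:
- the asymmetric O1–C2 ring closure, because no dependable catalyst exists for 6′-substituted 2′-hydroxychalcones and the closure is reversible, which could erode the ee;
- the aldol condensation, because a 2′,6′-disubstituted ketone and an ortho-substituted aldehyde would need long exposure to strong base;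
- the tertiary ether formation with its thermal rearrangement, two operations for one C–C bond through an ether that is labile to acid and heat.

The route rests on the C2–C1′ bond instead of a bond of ring C. Rings A and C are present from the start as a flat, achiral chromone, which is first dressed with the 6-prenyl group; ring B arrives last as the ortho-geranyl arylboronic acid. C2 is the β-carbon of the vinylogous ester O1–C2=C3–C4=O and carries only H besides ring B, so a rhodium-catalysed enantioselective 1,4-arylation joins the two halves, makes C2–C1′ and sets the only stereocentre in one irreversible C–C bond formation. No chalcone, aldol condensation or oxa-Michael closure occurs, and prenyl is brought in by cross-coupling at an iodide placed by the 5-OH group, so no allyl ether or sigmatropic step is needed.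

Key step: step 6

Assumption: with the (S,S) diene ligand the aryl group is taken to add to the Re face of chromone C2 (priorities O1 > C3 > H), by analogy with the sense of induction of this ligand on cyclic enones; were a trial to give the 2R product, the (R,R) ligand would be used instead.

Step 1
Reactants: 1 5,7-dihydroxy-4H-chromen-4-one
Product: 2 5-hydroxy-7-methoxy-4H-chromen-4-one
Conditions: MeI (1.1 equiv), K2CO3 (1.1 equiv), acetone, 40 °C
Reagents that add atoms: iodomethane, CI
Why: Williamson O-methylation, selective because the 7-OH is the acidic, vinylogous-acid phenol while the 5-OH is hydrogen-bonded to C4=O and should stay free with one equivalent of base.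

Step 2
Reactants: 2 5-hydroxy-7-methoxy-4H-chromen-4-one
Product: 3 5-hydroxy-6-iodo-7-methoxy-4H-chromen-4-one
Conditions: BnNMe3 ICl2 (1.05 equiv), CaCO3 (1.5 equiv), CH2Cl2/MeOH (5:2), rt, dark
Reagents that add atoms: benzyltrimethylammonium dichloroiodate, C[N+](C)(C)Cc1ccccc1.Cl[I-]Cl (gives the iodine)
Why: electrophilic aromatic iodination, in which the free chelated 5-OH of a 5-hydroxy-7-alkoxy chromone directs the iodine to its ortho position C6 (a fully O-alkylated ring would react at C8), with CaCO3 taking up the HCl.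

Step 3
Reactants: 3 5-hydroxy-6-iodo-7-methoxy-4H-chromen-4-one; 4 tributyl(3-methylbut-2-en-1-yl)stannane
Product: 5 5-hydroxy-7-methoxy-6-(3-methylbut-2-en-1-yl)-4H-chromen-4-one
Conditions: 4 (1.3 equiv), Pd(PPh3)4 (5 mol%), DMF, 90 °C, N2
Reagents that add atoms: none
Why: Stille coupling, in which zerovalent palladium inserts into C6–I, the allylic stannane transfers its α-carbon and reductive elimination gives the linear prenyl group, the chromone C2=C3 bond and the chelated phenol being inert.

Step 4
Reactants: 6 4-bromo-1,2-dimethoxybenzene; 7 geranyl bromide [(2E)-1-bromo-3,7-dimethylocta-2,6-diene]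
Product: 10 1-bromo-2-[(2E)-3,7-dimethylocta-2,6-dien-1-yl]-3,4-dimethoxybenzene, via aryllithium 8 (not isolated), via arylcopper 9 (not isolated)
Conditions: LiN(i-Pr)2 (LDA, commercial solution, 1.1 equiv), THF, −78 °C, 1 h; CuBr·SMe2 (1.1 equiv), −78 °C; 7 (1.2 equiv), −78 → −20 °C; aq NH4Cl
Reagents that add atoms: lithium diisopropylamide, CC(C)N([Li])C(C)C (gives the lithium of 8 only); CuBr·SMe2, CSC.[Cu]Br (gives the copper of 9 only); nothing from either stays in 10
Why: directed ortho-metalation at the most acidic C–H, between Br and the 2-OMe group, by an amide base that does not exchange bromine, followed by transmetalation to copper at −78 °C (which suppresses loss of LiBr to the aryne) and SN2 alkylation at the unhindered α-carbon of the primary allylic bromide, which keeps the E olefin.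

Step 5
Reactants: 10 1-bromo-2-[(2E)-3,7-dimethylocta-2,6-dien-1-yl]-3,4-dimethoxybenzene
Product: 13 {2-[(2E)-3,7-dimethylocta-2,6-dien-1-yl]-3,4-dimethoxyphenyl}boronic acid, via aryllithium 11 (not isolated), via lithium aryltrimethoxyborate 12 (not isolated)
Conditions: n-BuLi (1.05 equiv), THF, −78 °C, 20 min; B(OMe)3 (2 equiv), −78 °C → rt; 1 M HCl to pH 5, 0 °C
Reagents that add atoms: n-butyllithium, [Li]CCCC (gives the lithium of 11 and 12 only); trimethyl borate, COB(OC)OC (gives the boron, its methoxy groups stay in 12 only); water, O (gives the two OH groups of 13)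
Why: bromine–lithium exchange, faster than any deprotonation at −78 °C, then trapping of the aryllithium by the borate ester to the ate complex and mild acid hydrolysis that the trisubstituted olefins should tolerate.

Step 6
Reactants: 5 5-hydroxy-7-methoxy-6-(3-methylbut-2-en-1-yl)-4H-chromen-4-one; 13 {2-[(2E)-3,7-dimethylocta-2,6-dien-1-yl]-3,4-dimethoxyphenyl}boronic acid
Product: 14 (2S)-2-{2-[(2E)-3,7-dimethylocta-2,6-dien-1-yl]-3,4-dimethoxyphenyl}-5-hydroxy-7-methoxy-6-(3-methylbut-2-en-1-yl)-2,3-dihydro-4H-chromen-4-one (CNP0112088.1)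
Conditions: 13 (3 equiv), [RhCl(C2H4)2]2 (2.5 mol%), (S,S)-Ph-bod* [(1S,4S)-2,5-diphenylbicyclo[2.2.2]octa-2,5-diene] (5.5 mol%), KOH (5 mol%), 1,4-dioxane/H2O (10:1), 40 °C; aq NH4Cl; chromatography
Reagents that add atoms: none
Why: Hayashi–Miyaura asymmetric 1,4-addition, the reaction type known to give flavanones from chromones and arylboronic acids: boron-to-rhodium transmetalation gives an aryl–rhodium(diene) species, the chromone C2=C3 bond coordinates and inserts to form C2–C1′, and water protonates the resulting oxa-π-allyl rhodium enolate at C3, which returns Rh–OH. No ring is closed, since ring C is already in place and ring B is simply attached to it. C2 is the only new stereocentre and is set under ligand control, the C2-symmetric diene leaving only the Re face of C2 open to the aryl group, which gives 2S. The step needs 1,4- over 1,2-addition (secured by the soft aryl–rhodium and the vinylogous-ester polarisation that the chelated 5-OH strengthens), reaction at one of four C=C bonds (only the electron-poor C2=C3 bond binds and inserts, the trisubstituted prenyl and geranyl olefins do not), and survival of the base-labile product (near-neutral medium buffered by the boronic acid at 40 °C, irreversible C–C bond formation). The ortho-geranyl group should slow insertion and favour protodeboronation, which the three equivalents of 13 are meant to offset.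

Compound list
1 | 5,7-dihydroxy-4H-chromen-4-one | Oc1cc2occc(=O)c2c(O)c1 | starting material
2 | 5-hydroxy-7-methoxy-4H-chromen-4-one | COc1cc2occc(=O)c2c(O)c1 | intermediate
3 | 5-hydroxy-6-iodo-7-methoxy-4H-chromen-4-one | COc1cc2occc(=O)c2c(O)c1I | intermediate
4 | tributyl(3-methylbut-2-en-1-yl)stannane | CCCC[Sn](CCCC)(CCCC)CC=C(C)C | starting material
5 | 5-hydroxy-7-methoxy-6-(3-methylbut-2-en-1-yl)-4H-chromen-4-one | COc1cc2occc(=O)c2c(O)c1CC=C(C)C | intermediate
6 | 4-bromo-1,2-dimethoxybenzene | COc1ccc(Br)cc1OC | starting material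
7 | geranyl bromide, (2E)-1-bromo-3,7-dimethylocta-2,6-diene | BrC/C=C(\C)CCC=C(C)C | starting material
8 | (6-bromo-2,3-dimethoxyphenyl)lithium | COc1ccc(Br)c([Li])c1OC | intermediate
9 | (6-bromo-2,3-dimethoxyphenyl)copper | COc1ccc(Br)c([Cu])c1OC | intermediate
10 | 1-bromo-2-[(2E)-3,7-dimethylocta-2,6-dien-1-yl]-3,4-dimethoxybenzene | COc1ccc(Br)c(C/C=C(\C)CCC=C(C)C)c1OC | intermediate
11 | {2-[(2E)-3,7-dimethylocta-2,6-dien-1-yl]-3,4-dimethoxyphenyl}lithium | COc1ccc([Li])c(C/C=C(\C)CCC=C(C)C)c1OC | intermediate
12 | lithium {2-[(2E)-3,7-dimethylocta-2,6-dien-1-yl]-3,4-dimethoxyphenyl}trimethoxyborate | [Li+].COc1ccc([B-](OC)(OC)OC)c(C/C=C(\C)CCC=C(C)C)c1OC | intermediate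
13 | {2-[(2E)-3,7-dimethylocta-2,6-dien-1-yl]-3,4-dimethoxyphenyl}boronic acid | COc1ccc(B(O)O)c(C/C=C(\C)CCC=C(C)C)c1OC | intermediate
14 | (2S)-2-{2-[(2E)-3,7-dimethylocta-2,6-dien-1-yl]-3,4-dimethoxyphenyl}-5-hydroxy-7-methoxy-6-(3-methylbut-2-en-1-yl)-2,3-dihydro-4H-chromen-4-one | COc1cc2c(c(O)c1CC=C(C)C)C(=O)C[C@@H](c1ccc(OC)c(OC)c1C/C=C(\C)CCC=C(C)C)O2 | target

Total step count: 6. Longest linear sequence: 4 (steps 1, 2, 3, 6).

Steps most likely to fail

Step 6. Insertion of the ortho-geranyl aryl–rhodium may be slow, so that protodeboronation consumes 13. The 5-oxido-4-keto unit may bind rhodium as a chelate and slow turnover. Facial selectivity may be poor, or the product may lose ee by reversible ring opening. Fallback, from 5 and 10, back at 14: 5 would be silylated at both oxygens with TBSOTf (2.2 equiv) and 2,6-lutidine (1.1 equiv) in CH2Cl2 to the 4,5-bis(silyloxy)chromenylium triflate F1 (not isolated). The arylmagnesium bromide F2, made from 10 with Mg turnings and LiCl in THF, would add to C2 of this cation at −78 °C with CuBr·SMe2 (10 mol%) to give the racemic 2H-chromene silyl enol ether F3. HF·pyridine in THF would remove both silyl groups to the racemic flavanone F4, and the enantiomers would be separated by preparative HPLC on a chiral stationary phase to give 14.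

Step 4. The ortho-bromo aryllithium may lose LiBr to the aryne, the halogen may migrate, or the allylic bromide may be attacked at its γ-carbon to give the linalyl-type isomer. Fallback, from purchased 1-iodo-2,3-dimethoxybenzene F5, back at 10: NBS in MeCN would brominate para to the unhindered 3-OMe group to give 1-bromo-2-iodo-3,4-dimethoxybenzene F6. i-PrMgCl·LiCl (THF, −40 °C) would exchange only the iodine to give the arylmagnesium chloride F7, which should not eliminate at this temperature, and Li2CuCl4 (5 mol%) with 7 would give 10.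

Step 3. The stannane may transfer through its γ-carbon (1,1-dimethylallyl isomer), or coupling at the doubly ortho-substituted iodide may be sluggish. Fallback, from 3, back at 5: Stille coupling with allyltributylstannane (Pd(PPh3)4, DMF, 90 °C), which has no α/γ ambiguity, would give the 6-allyl chromone F8. Cross-metathesis with 2-methylbut-2-ene (second-generation Grubbs catalyst, RuCl2(=CHPh)(PCy3)(H2IMes), CH2Cl2, 40 °C) would turn allyl into prenyl and give 5.

Further compounds
F1 | step 6 | 4,5-bis[(tert-butyldimethylsilyl)oxy]-7-methoxy-6-(3-methylbut-2-en-1-yl)chromenylium trifluoromethanesulfonate | COc1cc2[o+]ccc(O[Si](C)(C)C(C)(C)C)c2c(O[Si](C)(C)C(C)(C)C)c1CC=C(C)C.[O-]S(=O)(=O)C(F)(F)F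
F2 | step 6 | {2-[(2E)-3,7-dimethylocta-2,6-dien-1-yl]-3,4-dimethoxyphenyl}magnesium bromide | COc1ccc([Mg]Br)c(C/C=C(\C)CCC=C(C)C)c1OC
F3 | step 6 | racemic 4,5-bis[(tert-butyldimethylsilyl)oxy]-2-{2-[(2E)-3,7-dimethylocta-2,6-dien-1-yl]-3,4-dimethoxyphenyl}-7-methoxy-6-(3-methylbut-2-en-1-yl)-2H-chromene | COc1cc2OC(c3ccc(OC)c(OC)c3C/C=C(\C)CCC=C(C)C)C=C(O[Si](C)(C)C(C)(C)C)c2c(O[Si](C)(C)C(C)(C)C)c1CC=C(C)C
F4 | step 6 | racemic 2-{2-[(2E)-3,7-dimethylocta-2,6-dien-1-yl]-3,4-dimethoxyphenyl}-5-hydroxy-7-methoxy-6-(3-methylbut-2-en-1-yl)-2,3-dihydro-4H-chromen-4-one | COc1cc2c(c(O)c1CC=C(C)C)C(=O)CC(c1ccc(OC)c(OC)c1C/C=C(\C)CCC=C(C)C)O2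
F5 | step 4 | 1-iodo-2,3-dimethoxybenzene | COc1cccc(I)c1OC
F6 | step 4 | 1-bromo-2-iodo-3,4-dimethoxybenzene | COc1ccc(Br)c(I)c1OC
F7 | step 4 | (6-bromo-2,3-dimethoxyphenyl)magnesium chloride | COc1ccc(Br)c([Mg]Cl)c1OC
F8 | step 3 | 5-hydroxy-7-methoxy-6-(prop-2-en-1-yl)-4H-chromen-4-one | COc1cc2occc(=O)c2c(O)c1CC=C
A1 | direct plan | 1-[2-hydroxy-4-methoxy-6-(2-methylbut-3-en-2-yloxy)phenyl]ethan-1-one | CC(=O)c1c(O)cc(OC)cc1OC(C)(C)C=C
A2 | direct plan | 2-[(2E)-3,7-dimethylocta-2,6-dien-1-yl]-3,4-dimethoxybenzaldehyde | COc1ccc(C=O)c(C/C=C(\C)CCC=C(C)C)c1OC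
A3 | direct plan | (2E)-3-{2-[(2E)-3,7-dimethylocta-2,6-dien-1-yl]-3,4-dimethoxyphenyl}-1-[2-hydroxy-4-methoxy-6-(2-methylbut-3-en-2-yloxy)phenyl]prop-2-en-1-one | COc1cc(O)c(C(=O)/C=C/c2ccc(OC)c(OC)c2C/C=C(\C)CCC=C(C)C)c(OC(C)(C)C=C)c1
A4 | direct plan | (2S)-2-{2-[(2E)-3,7-dimethylocta-2,6-dien-1-yl]-3,4-dimethoxyphenyl}-7-methoxy-5-(2-methylbut-3-en-2-yloxy)-2,3-dihydro-4H-chromen-4-one | COc1cc2c(c(OC(C)(C)C=C)c1)C(=O)C[C@@H](c1ccc(OC)c(OC)c1C/C=C(\C)CCC=C(C)C)O2
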